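The flasks are read at 12 h, but the delta run stops at 80.0 min, so I need a clock that can be carried 9.00 times as far.

| setting | delta | oak | ash | birch |
|---|---|---|---|---|
| substrate | 0.050 M | 0.10 M | 0.10 M | 0.10 M |
| gas | 3.5 mM (held) | 3.5 mM (held) | 3.5 mM (held) | 3.5 mM (held) |
| temperature | −40 °C | −40 °C | −20 °C | 0 °C |
| remark | run made earlier |  |  |  |
| time |  | 12 h | 12 h | 12 h |

- delta (time / min: target / %, substrate / %): 6.00: 6, 100; 10.0: 0, 100; 15.0: 2, 96; 25.0: 6, 97; 40.0: 10, 90; 80.0: 18, 78

(readings scatter by 2 percentage points)

- the best flask by amount of target, in percent of the substrate charged; "all alike" if 1.5 percentage points covers them all (oak / ash / birch / all alike)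
- amount of target at the end, in percent of the substrate charged, oak
- amount of target at the end, in percent of the substrate charged, ash
- amount of target at the end, in percent of the substrate charged, birch

- at the start none of the gas is in solution
- the earlier runs do not show what temperature does; that part of a forecast is a guess

The nearly constant thing here is the gas in solution, held at 3.5 mM, so I freeze it and let substrate fall exponentially, the pseudo-first-order picture. The last delta reading, 78% of the charge left, gives 0.00311 /min as the frozen-gas clock, the fraction of standing substrate that reacts per minute at −40 °C.

But the gas starts out of solution, so a lag may spoil this. The clock gives 88.3% left at 40.0 min against a reading of 90%, which lies within the scatter of 2 percentage points, so I ignore the lag. Is the gas really frozen, though? If one gas goes with one substrate, delta has already used 3.14 fills of the solution without a visible bend. Oak, at the conversion this clock gives it by 12 h, asks 25.5 fills, a doubt I keep.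

In oak the clock leaves 10.7% of the substrate at 12 h, so 89.3% is converted. Yet conversion is not target: delta's balance lacks 4 points, which the scatter can neither confirm nor dismiss. Carrying delta's reading of target per substrate lost, 81.8%, gives 73.0%, so I commit to oak's target lying between that and 89.3%. Warming should speed the clock, but the unread loss may speed with it, so I rank oak as the one flask I can reckon.

The forecast differs, putting ash on top with 83% for oak, 91% for ash and 85% for birch: “Warming should speed the reaction”.

The flasks give 75.5% in oak, 45.1% in ash and 4.48% in birch, so oak is best.

    substrate + reagent ⇌ target (K = 3300 /M, k = 4.84 /M/min, Ea = 41.0 kJ/mol, ΔH = −36.0 kJ/mol)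
    substrate + target → side product (k = 0.0746 /M/min, Ea = 62.0 kJ/mol)
    gas ⇌ reagent, rate k3*(csat - [reagent]) (kL = 0.408 /min)
    (constants at −20 °C)

Oak keeps 11% of its substrate where the clock said 10.7%, with reagent at 0.00343 M. The delta charge run on to 12 h holds 81.7% target, so against the same clock its gap is 7.6 points, while oak's is 14 points, about twice as wide. Part of oak's gap is the passing of substrate and target into side product: struck out, oak holds 86.4%. The same step is the main reason for birch, which without it holds 76.8% instead of 4.48%.

The numbers in the tables come from a simulation from invented constants, and the scatter is random.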